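If a flask holds 2.5 mol% of second catalyst and little material can be spared, the first thing to count is how often each second catalyst has turned over.

the same everywhere: second catalyst 2.5 mol%
- Saturday's: starting material 0.40 M; reagent 0.90 equiv; free catalyst 0.1 mol%; run made earlier
- Friday's: starting material 0.40 M; reagent 0.90 equiv; free catalyst 0.4 mol%; run made earlier
- Tuesday's: starting material 0.20 M; reagent 0.90 equiv; free catalyst 0.2 mol%; run made earlier
- elm: starting material 0.40 M; reagent 0.900 equiv; free catalyst 0.2 mol%; time 10 min
- larch: starting material 0.40 M; reagent 0.900 equiv; free catalyst 0.2 mol%; time 4.0 min

| run | time / min | target / % | starting material / % |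
|---|---|---|---|
| Saturday's | 0.200 | 3.0 | 59.5 |
| Saturday's | 0.667 | 10.4 | 35.7 |
| Saturday's | 1.00 | 16.6 | 30.8 |
| Saturday's | 1.50 | 21.3 | 23.8 |
| Saturday's | 2.50 | 28.4 | 15.5 |
| Friday's | 0.200 | 5.1 | 50.4 |
| Friday's | 0.333 | 7.1 | 46.1 |
| Friday's | 0.667 | 12.0 | 34.1 |
| Friday's | 1.33 | 23.4 | 24.2 |
| Friday's | 2.50 | 30.6 | 13.0 |
| Tuesday's | 0.200 | 2.2 | 62.5 |
| Tuesday's | 0.333 | 1.2 | 54.5 |
| Tuesday's | 0.667 | 5.9 | 50.4 |
| Tuesday's | 1.33 | 11.3 | 35.8 |
| Tuesday's | 2.50 | 19.6 | 25.8 |

(scatter of a reading: 1 percentage point)

- in percentages every species weighs as the starting material in it: one side product counts as two

1. which of the two there is more of at the end, counted by the starting material in each, elm (side product / target)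
2. which of the two there is more of at the end, counted by the starting material in each, larch (side product / target)
3. final target, as a percentage of the starting material charged, in elm
4. final target, as a percentage of the starting material charged, in larch

What do you count? Turnovers: target as a percentage of the charge, divided by the loading. Saturday's run stands at 11.4 turnovers at 2.50 min.

How fast do they come? Between its last two readings, Saturday's run gains target at 0.361 /min for each unit of starting material standing. Dividing by the loading gives the turnover constant 14.5 /min: the turnover frequency with the whole charge still standing.

Does free catalyst matter? Friday's run, with four times the free catalyst, reads 13.2 /min, so I carry Saturday's reading to elm and larch. Tuesday's run at 0.20 M reads lower, 9.21 /min, so the constant holds for 0.40 M.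

And your answer? At 2.50 min the two runs average 29.5% target and 14.3% starting material. Saturday's starting material is falling at 0.429 /min. Adding the turnovers still to come, I reckon 35.2% target in larch and 41.0% in elm. The shortfall at 2.50 min, 56.2%, I read as side product, which stays ahead in both.

Where is that weak? Saturday's run has lost 37.5% of its charge as unread material by 0.200 min. If part of that is a held form that can still give target, my elm figure is low.

The forecast gives 40% for elm and 35% for larch, close to mine, with side product ahead: “Side product stays ahead in both.”

Elm gives 45.6% target and 52.2% side product; larch gives 36.4% and 50.3%.

    starting material + free catalyst ⇌ free catalyst + open intermediate (K = 0.690, k = 170 /M/s)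
    second catalyst + open intermediate ⇌ catalyst intermediate (K = 16.0 /M, k = 1.10 /M/s)
    reagent + catalyst intermediate → second catalyst + target (k = 16.0 /M/s)
    target → over-reaction product (k = 2.00 × 10⁻⁶ /s)
    starting material + open intermediate → side product (k = 0.0610 /M/s)

Up to 1.00 min in elm, the passing of starting material into open intermediate has 74% of its turnover behind it, more than the 37% of the capture of open intermediate by second catalyst. At 10.0 min, 0.878% of elm's charge still stands as open intermediate. From 5.00 min to 10.0 min, with starting material taken as its logarithmic mean, elm's turnover constant comes to 16.8 /min, higher than the 14.5 /min read earlier. The neighbour with 6.2 mol% of second catalyst ends on 66.1% target, which at elm's 16.8 /min means an average of about 6.35% starting material standing over its 10 min.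

Readings and results were generated by integration with constants of no real substance.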